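**Strategy**

The route rests on disconnecting the diaryl ether bond between O3 of ring A and C4 of ring B. Ring A is a catechol whose O4 carries the sulfate in the target; with O4 masked as an allyl ether, O3–H is the only phenol, and the para position of ring B carries a boronic acid. A Chan–Lam coupling then forms the O3–C4 bond and closes the 24-membered meta,para-cyclophane in one operation. The precursor is a linear N5-Boc triamine bearing the (E)-4-allyloxy-3-hydroxycinnamoyl group on N10 and the (E)-4-boronocinnamoyl group on N1, assembled from two amides by reductive amination. Deallylation, sulfation and Boc removal finish the synthesis.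

Key step: step 8

Remark: the triamine nitrogens are numbered N1 (propyl end), N5 (central) and N10 (butyl end); the target is drawn as the neutral hydrogen sulfate and is expected to be isolated as the inner salt with N5 protonated.

**Route**

Step 1
Reactants: 1 3,4-dihydroxybenzaldehyde
Product: 2 4-(allyloxy)-3-hydroxybenzaldehyde
Conditions: allyl bromide (1.1 equiv), NaHCO3 (1.5 equiv), NaI (0.3 equiv), DMF, 40 °C
Reagents that add atoms: allyl bromide, C=CCBr
Why: Williamson etherification under a hydrogencarbonate base that deprotonates only the more acidic 4-OH (para to the formyl group), so that the allyl group should go to O4 and O3–H should stay free.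

Step 2
Reactants: 2 4-(allyloxy)-3-hydroxybenzaldehyde
Product: 4 (E)-3-[4-(allyloxy)-3-hydroxyphenyl]prop-2-enoic acid, via arylidenemalonic acid 3 (not isolated)
Conditions: malonic acid (2 equiv), piperidine (0.1 equiv), pyridine, 90 °C
Reagents that add atoms: malonic acid, OC(=O)CC(=O)O
Why: Knoevenagel–Doebner condensation, in which the arylidenemalonic acid formed under piperidine catalysis loses CO2 in hot pyridine to give the conjugated acid as the thermodynamically preferred (E)-alkene, well below the temperature at which the aryl allyl ether would undergo Claisen rearrangement.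

Step 3
Reactants: 4 (E)-3-[4-(allyloxy)-3-hydroxyphenyl]prop-2-enoic acid; 5 tert-butyl N-(4-aminobutyl)carbamate
Product: 6 tert-butyl N-[4-[[(E)-3-[4-(allyloxy)-3-hydroxyphenyl]prop-2-enoyl]amino]butyl]carbamate
Conditions: DIC (1.1 equiv), HOBt (1.1 equiv), DMF, 0 °C to rt
Reagents that add atoms: none
Why: Carbodiimide/HOBt amide coupling, in which the primary amine of 5 outcompetes the ring A phenol for the active ester, so that O3–H needs no protection.

Step 4
Reactants: 6 tert-butyl N-[4-[[(E)-3-[4-(allyloxy)-3-hydroxyphenyl]prop-2-enoyl]amino]butyl]carbamate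
Product: 7 (E)-N-(4-aminobutyl)-3-[4-(allyloxy)-3-hydroxyphenyl]prop-2-enamide hydrochloride
Conditions: HCl (4 M in 1,4-dioxane), rt
Reagents that add atoms: hydrogen chloride, Cl
Why: Acidolysis of the tert-butyl carbamate, which should leave the aryl allyl ether, the phenol and the (E)-propenamide untouched and deliver the primary amine as a storable hydrochloride.

Step 5
Reactants: 8 (E)-3-(4-boronophenyl)prop-2-enoic acid; 9 3,3-diethoxypropan-1-amine
Product: 10 [4-[(E)-3-[(3,3-diethoxypropyl)amino]-3-oxoprop-1-enyl]phenyl]boronic acid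
Conditions: DIC (1.1 equiv), HOBt (1.1 equiv), DMF, 0 °C to rt
Reagents that add atoms: none
Why: Carbodiimide/HOBt amide coupling, which tolerates a free arylboronic acid, places the ring B acid on the nitrogen that becomes N1 while the aldehyde needed for chain assembly stays masked as its diethyl acetal.

Step 6
Reactants: 10 [4-[(E)-3-[(3,3-diethoxypropyl)amino]-3-oxoprop-1-enyl]phenyl]boronic acid
Product: 11 [4-[(E)-3-oxo-3-[(3-oxopropyl)amino]prop-1-enyl]phenyl]boronic acid
Conditions: 1 M aq HCl, THF, rt
Reagents that add atoms: water, O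
Why: Acid-catalysed acetal hydrolysis at room temperature, mild enough to spare the arylboronic acid and the propenamide, frees the β-amido aldehyde, which cannot cyclise onto its amide nitrogen and is used at once.

Step 7
Reactants: 7 (E)-N-(4-aminobutyl)-3-[4-(allyloxy)-3-hydroxyphenyl]prop-2-enamide hydrochloride; 11 [4-[(E)-3-oxo-3-[(3-oxopropyl)amino]prop-1-enyl]phenyl]boronic acid
Product: 14 N10-[(E)-4-allyloxy-3-hydroxycinnamoyl]-N1-[(E)-4-boronocinnamoyl]-N5-Boc-spermidine, via aldimine 12 (not isolated), via N5-H secondary amine 13 (not isolated)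
Conditions: Et3N (2.5 equiv), CH2Cl2/DMF, rt, 1 h; then Boc2O (1.2 equiv), NaBH(OAc)3 (2 equiv), rt
Reagents that add atoms: di-tert-butyl dicarbonate, CC(C)(C)OC(=O)OC(=O)OC(C)(C)C
Why: Tandem reductive amination and N-Boc protection, in which NaBH(OAc)3 reduces the preformed aldimine without touching the propenamides or the boronic acid and Boc2O traps the secondary amine as it forms, which suppresses a second alkylation and installs the N5 carbamate in the same flask.

Step 8
Reactants: 14 N10-[(E)-4-allyloxy-3-hydroxycinnamoyl]-N1-[(E)-4-boronocinnamoyl]-N5-Boc-spermidine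
Product: 15 24-membered N5-Boc macrocyclic diaryl ether with ring A O4 allyl ether
Conditions: Cu(OAc)2 (1.0 equiv), pyridine (10 equiv), powdered 4 Å molecular sieves, O2 (1 atm), CH2Cl2, rt; 14 in CH2Cl2/DMF 9:1 added by syringe pump over 20 h to a final 1 mM
Reagents that add atoms: none
Why: The ring B aryl group is transferred from boron to divalent copper, the ring A O3 phenoxide binds, oxidation (by O2 or a second divalent copper centre) gives an aryl(aryloxy) trivalent copper species, and C–O reductive elimination forms the O3(ring A)–C4(ring B) bond while O2 returns monovalent copper to the divalent state, so that the copper salt is not consumed. The closest known reaction type is the Chan–Lam diaryl ether synthesis from phenols and arylboronic acids, which has been used to close macrocyclic diaryl ethers under high dilution. The single new ring, a 24-membered meta,para-cyclophane, is closed by intramolecular O-arylation in an end-to-end macrocyclisation, and the long flexible N5-Boc triamine tether should let O3 of ring A reach C4 of ring B without strain. No stereocentre is formed, and room temperature with a weak pyridine base leaves both (E)-propenamides, the Boc group and the allyl ether unchanged. Regioselectivity for O3 over O4 is secured by the allyl ether on O4, chemoselectivity for oxygen over nitrogen by the much greater acidity of the phenol than of the two amide N–H groups together with the Boc group on N5, and ring closure over oligomer formation by slow addition at about 1 mM.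

Step 9
Reactants: 15 24-membered N5-Boc macrocyclic diaryl ether with ring A O4 allyl ether
Product: 16 24-membered N5-Boc macrocyclic diaryl ether with free ring A O4 phenol
Conditions: Pd(PPh3)4 (5 mol%), morpholine (10 equiv), THF, rt
Reagents that add atoms: none
Why: Tsuji–Trost-type deallylation, in which zerovalent palladium ionises the aryl allyl ether to a π-allyl complex and the O4 phenoxide and morpholine captures the allyl group, under neutral conditions that spare the Boc group, the diaryl ether and both propenamides.

Step 10
Reactants: 16 24-membered N5-Boc macrocyclic diaryl ether with free ring A O4 phenol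
Product: 17 sodium salt of the N5-Boc macrocyclic ring A O4 sulfate
Conditions: SO3·pyridine (5 equiv), DMF, rt; then aq NaHCO3
Reagents that add atoms: sulfur trioxide–pyridine complex, O=S(=O)([O-])[n+]1ccccc1; sodium hydrogencarbonate, OC(=O)[O-].[Na+]
Why: O-Sulfation of the only free hydroxyl group with the sulfur trioxide–pyridine complex, which does not sulfate amide N–H groups or the N5 carbamate under these conditions, followed by isolation as the sodium salt in which the aryl sulfate monoester is stable.

Step 11
Reactants: 17 sodium salt of the N5-Boc macrocyclic ring A O4 sulfate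
Product: 18 target macrocycle (N5-H with ring A O4 hydrogen sulfate)
Conditions: CF3CO2H/H2O 9:1, 0 °C, 1 h; precipitation with cold Et2O; reversed-phase chromatography
Reagents that add atoms: none
Why: Acidolysis of the N5 tert-butyl carbamate in cold aqueous CF3CO2H, conditions under which Boc groups are lost quickly while aryl sulfate monoesters of the sulfotyrosine type are known to persist, so that the target should be obtained as its inner salt.

**Compound list**

1 | 3,4-dihydroxybenzaldehyde | O=Cc1ccc(O)c(O)c1 | starting material
2 | 4-(allyloxy)-3-hydroxybenzaldehyde | C=CCOc1ccc(C=O)cc1O | intermediate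
3 | 2-[[4-(allyloxy)-3-hydroxyphenyl]methylidene]propanedioic acid (not isolated) | C=CCOc1ccc(C=C(C(=O)O)C(=O)O)cc1O | intermediate
4 | (E)-3-[4-(allyloxy)-3-hydroxyphenyl]prop-2-enoic acid | C=CCOc1ccc(/C=C/C(=O)O)cc1O | intermediate
5 | tert-butyl N-(4-aminobutyl)carbamate (N-Boc-1,4-diaminobutane) | NCCCCNC(=O)OC(C)(C)C | starting material
6 | tert-butyl N-[4-[[(E)-3-[4-(allyloxy)-3-hydroxyphenyl]prop-2-enoyl]amino]butyl]carbamate | C=CCOc1ccc(/C=C/C(=O)NCCCCNC(=O)OC(C)(C)C)cc1O | intermediate
7 | (E)-N-(4-aminobutyl)-3-[4-(allyloxy)-3-hydroxyphenyl]prop-2-enamide hydrochloride | C=CCOc1ccc(/C=C/C(=O)NCCCCN)cc1O.Cl | intermediate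
8 | (E)-3-(4-boronophenyl)prop-2-enoic acid | O=C(O)/C=C/c1ccc(B(O)O)cc1 | starting material
9 | 3,3-diethoxypropan-1-amine | CCOC(CCN)OCC | starting material
10 | [4-[(E)-3-[(3,3-diethoxypropyl)amino]-3-oxoprop-1-enyl]phenyl]boronic acid | CCOC(CCNC(=O)/C=C/c1ccc(B(O)O)cc1)OCC | intermediate
11 | [4-[(E)-3-oxo-3-[(3-oxopropyl)amino]prop-1-enyl]phenyl]boronic acid | O=CCCNC(=O)/C=C/c1ccc(B(O)O)cc1 | intermediate
12 | aldimine from 7 (free base) and 11 (not isolated) | C=CCOc1ccc(/C=C/C(=O)NCCCCN=CCCNC(=O)/C=C/c2ccc(B(O)O)cc2)cc1O | intermediate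
13 | N10-[(E)-4-allyloxy-3-hydroxycinnamoyl]-N1-[(E)-4-boronocinnamoyl]spermidine, N5-H (not isolated) | C=CCOc1ccc(/C=C/C(=O)NCCCCNCCCNC(=O)/C=C/c2ccc(B(O)O)cc2)cc1O | intermediate
14 | N10-[(E)-4-allyloxy-3-hydroxycinnamoyl]-N1-[(E)-4-boronocinnamoyl]-N5-Boc-spermidine (cyclisation precursor) | C=CCOc1ccc(/C=C/C(=O)NCCCCN(C(=O)OC(C)(C)C)CCCNC(=O)/C=C/c2ccc(B(O)O)cc2)cc1O | intermediate
15 | 24-membered N5-Boc macrocyclic diaryl ether, ring A O4 allyl ether, both propenamides (E) | O=C1/C=C/c2ccc(OCC=C)c(c2)Oc2ccc(cc2)/C=C/C(=O)NCCCN(C(=O)OC(C)(C)C)CCCCN1 | intermediate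
16 | 24-membered N5-Boc macrocyclic diaryl ether, ring A O4 phenol | O=C1/C=C/c2ccc(O)c(c2)Oc2ccc(cc2)/C=C/C(=O)NCCCN(C(=O)OC(C)(C)C)CCCCN1 | intermediate
17 | sodium salt of the N5-Boc macrocyclic ring A O4 sulfate | O=C1/C=C/c2ccc(OS(=O)(=O)[O-])c(c2)Oc2ccc(cc2)/C=C/C(=O)NCCCN(C(=O)OC(C)(C)C)CCCCN1.[Na+] | intermediate
18 | CID124202369, N5-H macrocycle with ring A O4 hydrogen sulfate | O=C1/C=C/c2ccc(OS(=O)(=O)O)c(c2)Oc2ccc(cc2)/C=C/C(=O)NCCCNCCCCN1 | target

**Step count**

Total steps: 11. Longest linear sequence: 9 steps (steps 1, 2, 3, 4, 7, 8, 9, 10, 11).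

**Steps most likely to fail**

1. Step 8. At the dilution needed for ring closure the steps at copper are slow. Protodeboronation or oxidative hydroxylation of the boronic acid, oxidation of the electron-rich ring A phenol, or chain growth to oligomers may then outrun cyclisation. The fallback makes the ether between two small fragments and closes the ring at N5 instead. It sets out from 6 and 10, which are joined by an intermolecular Chan–Lam coupling at normal concentration (Cu(OAc)2, pyridine, 4 Å molecular sieves, CH2Cl2, air, rt) to give the open-chain diaryl ether carbamate acetal F1. Aqueous HCl in dioxane should remove the Boc group and the acetal together to give the amino aldehyde hydrochloride F2. Slow addition of F2 to Et3N and NaBH(OAc)3 in CH2Cl2/DMF at high dilution should close the 24-membered ring through the macrocyclic imine F3 to the macrocyclic secondary amine F4. Boc2O then converts F4 into 15, where the route is rejoined.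

2. Step 11. Acid-promoted loss of SO3 from the aryl sulfate monoester may compete with cleavage of the carbamate, above all if the acid is concentrated or warmed during isolation. The fallback carries the sulfate through the acid step as a diester. It sets out from 16, which with 2,2,2-trichloroethyl chlorosulfate, Et3N and DMAP in THF should give the acid-stable aryl 2,2,2-trichloroethyl sulfate F5. CF3CO2H in CH2Cl2 removes the Boc group to give the amine trifluoroacetate F6. Zn dust and HCO2NH4 in MeOH at rt then unmask the sulfate by reductive fragmentation of the trichloroethyl group and rejoin the route at 18.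

3. Step 7. Double alkylation of the primary amine, self-condensation or β-elimination of the β-amido aldehyde before the imine is reduced, and acylation of the ring A phenol by Boc2O may lower the return. The fallback builds the precursor by acylating a preformed triamine instead of forming the N5–C bond. It sets out from 4, which is coupled (DIC, HOBt, DMF) with commercial tert-butyl N-(4-aminobutyl)-N-[3-(tert-butoxycarbonylamino)propyl]carbamate (NCCCCN(C(=O)OC(C)(C)C)CCCNC(=O)OC(C)(C)C) to give the N10 amide di-Boc compound F7. HCl in dioxane gives the N10-acyl triamine dihydrochloride F8. The N-hydroxysuccinimide ester F9, made from 8 with N-hydroxysuccinimide and DIC, should acylate the primary N1 amine of F8 in preference to the secondary N5 amine (Et3N, DMF, −20 °C). This gives 13, where the route is rejoined and Boc2O leads to 14 as in step 7.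

**Further compounds**

F1 | step 8 | tert-butyl N-[4-[[(E)-3-[4-(allyloxy)-3-[4-[(E)-3-[(3,3-diethoxypropyl)amino]-3-oxoprop-1-enyl]phenoxy]phenyl]prop-2-enoyl]amino]butyl]carbamate | C=CCOc1ccc(/C=C/C(=O)NCCCCNC(=O)OC(C)(C)C)cc1Oc1ccc(/C=C/C(=O)NCCC(OCC)OCC)cc1
F2 | step 8 | (E)-N-(4-aminobutyl)-3-[4-(allyloxy)-3-[4-[(E)-3-oxo-3-[(3-oxopropyl)amino]prop-1-enyl]phenoxy]phenyl]prop-2-enamide hydrochloride | C=CCOc1ccc(/C=C/C(=O)NCCCCN)cc1Oc1ccc(/C=C/C(=O)NCCC=O)cc1.Cl
F3 | step 8 | 24-membered macrocyclic imine (C=N at N5), ring A O4 allyl ether | O=C1/C=C/c2ccc(OCC=C)c(c2)Oc2ccc(cc2)/C=C/C(=O)NCCC=NCCCCN1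
F4 | step 8 | 24-membered N5-H macrocyclic diaryl ether, ring A O4 allyl ether | O=C1/C=C/c2ccc(OCC=C)c(c2)Oc2ccc(cc2)/C=C/C(=O)NCCCNCCCCN1
F5 | step 11 | N5-Boc macrocyclic ring A O4 2,2,2-trichloroethyl sulfate | O=C1/C=C/c2ccc(OS(=O)(=O)OCC(Cl)(Cl)Cl)c(c2)Oc2ccc(cc2)/C=C/C(=O)NCCCN(C(=O)OC(C)(C)C)CCCCN1
F6 | step 11 | N5-H macrocyclic ring A O4 2,2,2-trichloroethyl sulfate, trifluoroacetate salt | O=C1/C=C/c2ccc(OS(=O)(=O)OCC(Cl)(Cl)Cl)c(c2)Oc2ccc(cc2)/C=C/C(=O)NCCCNCCCCN1.OC(=O)C(F)(F)F
F7 | step 7 | tert-butyl N-[4-[[(E)-3-[4-(allyloxy)-3-hydroxyphenyl]prop-2-enoyl]amino]butyl]-N-[3-[(tert-butoxycarbonyl)amino]propyl]carbamate | C=CCOc1ccc(/C=C/C(=O)NCCCCN(C(=O)OC(C)(C)C)CCCNC(=O)OC(C)(C)C)cc1O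
F8 | step 7 | (E)-3-[4-(allyloxy)-3-hydroxyphenyl]-N-[4-[(3-aminopropyl)amino]butyl]prop-2-enamide dihydrochloride | C=CCOc1ccc(/C=C/C(=O)NCCCCNCCCN)cc1O.Cl.Cl
F9 | step 7 | 2,5-dioxopyrrolidin-1-yl (E)-3-(4-boronophenyl)prop-2-enoate | O=C(ON1C(=O)CCC1=O)/C=C/c1ccc(B(O)O)cc1
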